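The oak run cannot keep its target: between 10.0 h and 30.0 h the reading falls from 24% to 4%, which we read as a first-order loss of 0.0896 h⁻¹, while other capture product reads about 14.7% throughout.

- oak: starting material 0.99 M; first nucleophile 1.5 M; gas 200 mM (held); run made earlier
- flask: starting material 0.99 M; first nucleophile 2.97 M; gas 200 mM (held); time 25 h

- oak (time / h: target / %, other capture product / %): 4.00: 34, 16; 10.0: 24, 16; 20.0: 9, 11; 30.0: 4, 16

(each reading ± 2 percentage points)

- at the start none of second nucleophile is dissolved
- what was read earlier has a scatter of 2 percentage points, one standard deviation
- steps that have been proposed: first nucleophile + intermediate -> target; intermediate -> solvolysis product; second nucleophile + intermediate -> other capture product; starting material -> intermediate; target -> over-reaction product; gas <-> second nucleophile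

1. share of target in target plus other capture product at 40 s
2. share of target in target plus other capture product at 25 h

So we turn the question round: what must be true for target to lead other capture product in the flask at 25 h? At that loss, target formed must exceed other capture product by the level factor, the exponential of loss times time, 9.39.

We take the short-lived intermediate as used as fast as it is made, so the two captures split it in the ratio of their rates. Second nucleophile starts at none in both and both are held at 200 mM of gas, so we assume the same course of c(second nucleophile) in the oak run and the flask; this capture ratio (a selectivity factor) then goes with c(first nucleophile). In the oak run, target at 4.00 h, carried back by the loss, gives 48.7% formed, a ratio of 3.30. The flask charges twice the first nucleophile of the oak run, so its ratio is 6.53, below the level factor, and our share at 25 h is 41.0%.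

The forecast gives a higher 44% at 25 h, and 92% at 40 s, of which it says: “The dissolution rate is unconstrained, so this range is wide.”

The flask gives 98.9% at 40 s and 46.2% at 25 h, and target and other capture product stand level in it at 23.1 h. At 25 h, target plus over-reaction product in the flask stand at 6.13 times other capture product, under the flask's own level factor, target formed over target left, of 7.14, and the share lies below half.

    first nucleophile + intermediate → target (k = 0.00490 M⁻¹ s⁻¹)
    intermediate → solvolysis product (k = 0.00560 s⁻¹)
    second nucleophile + intermediate → other capture product (k = 0.0360 M⁻¹ s⁻¹)
    starting material → intermediate (k = 0.00150 s⁻¹)
    target → over-reaction product (k = 2.20 × 10⁻⁵ s⁻¹)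
    gas ⇌ second nucleophile, rate k6*(csat - [second nucleophile]) (kL = 9.10 × 10⁻⁴ s⁻¹)

In the neighbour flask charged with 1.8 M, the oak ratio scales to 3.96, lower than for the flask, and against our level factor of 9.39 from the oak readings that gives a share of 29.7%. The computed neighbour gives 35.2%.

The runs stem from a simulated flask with made-up constants; scatter was added.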